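Assumptions: "1,3" follows IUPAC quinic acid numbering. The SMILES decodes as (1R,3R,4S,5R), with O‑1, O‑3 and O‑4 on one face and O‑5 and CO2H on the other. The acyl groups sit on the tertiary O‑1 and on the axial O‑3 that is cis to 4‑OH, so the compound is cynarin in the natural (−)‑quinic acid series. 5‑Bromo‑2,2‑dimethyl‑1,3‑benzodioxole is taken as a catalogue building block.

## Retrosynthetic overview
1. Target ⇒ fully ketal‑masked diester by one global acidolysis. The 4,5‑diol is masked as a butane‑2,3‑diacetal (BDA) and both catechols as acetonides.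
2. Both acyl C–O bonds (O‑1 and O‑3) are cut together. This gives BDA‑quinic acid (free CO2H, 1‑OH, 3‑OH) and two equivalents of acetonide‑protected (E)‑caffeic aldehyde, joined in a single anodic NHC oxidative esterification.
3. BDA‑acid ⇒ (−)‑quinic acid by acetalisation of the only trans‑diequatorial diol, then saponification. Enal ⇒ aryl bromide + acrolein acetal (Heck).
4. Rings: the carbocycle and both arenes are bought. The only ring made is the temporary trans‑fused 1,4‑dioxane, formed in step 1 and opened in the last step. All four stereocentres come from quinic acid, and no C–O bond at a stereocentre is ever broken.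

## Route

**Step 1**
Reactants: 1, (−)‑quinic acid; 2, butane‑2,3‑dione
Product: 3, methyl 4,5‑O‑[(2S,3S)‑2,3‑dimethoxybutane‑2,3‑diyl]quinate (trans‑fused dioxane, both OMe axial; 1‑OH and 3‑OH free and syn‑diaxial)
Conditions: 2 (1.3 equiv), HC(OMe)3 (4 equiv), p‑TsOH·H2O (5 mol %), MeOH, reflux, 18 h
Reagents that add atoms: methanol, CO; trimethyl orthoformate, COC(OC)OC
Why: Thermodynamically controlled butane‑2,3‑diacetal formation selects the only trans‑diequatorial 1,2‑diol (O4/O5) with concurrent Fischer esterification, and the two temporary acetal centres are set (S,S) by the diol through the double anomeric effect.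

**Step 2**
Reactants: 3
Product: 4, 4,5‑O‑[(2S,3S)‑2,3‑dimethoxybutane‑2,3‑diyl]quinic acid (free CO2H, 1‑OH, 3‑OH)
Conditions: LiOH (2 equiv), THF/H2O 3:1, rt, 3 h; then 10 % citric acid to pH 3, EtOAc
Reagents that add atoms: lithium hydroxide, [Li+].[OH-]; water, O
Why: This is an ordinary BAc2 saponification; C1 has no α‑H so nothing can epimerise, and the BDA acetal is stable to base and to the mild acidic work‑up.

**Step 3**
Reactants: 5, 5‑bromo‑2,2‑dimethyl‑1,3‑benzodioxole; 6, acrolein diethyl acetal (3,3‑diethoxyprop‑1‑ene)
Product: 7, (E)‑3‑(2,2‑dimethyl‑1,3‑benzodioxol‑5‑yl)prop‑2‑enal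
Conditions: 6 (3 equiv), Pd(OAc)2 (3 mol %), nBu4NOAc (2 equiv), K2CO3, KCl, DMF, 90 °C; then 2 M HCl, rt, 10 min
Reagents that add atoms: water, O (aldehyde oxygen after acetal hydrolysis)
Why: Mizoroki–Heck arylation of the acrolein acetal under Jeffery‑type conditions gives the E‑alkene by syn‑insertion and syn β‑H elimination, and the brief dilute‑acid work‑up unmasks the aldehyde without touching the catechol ketal.

**Step 4 (key step)**
Reactants: 4; 7 (3.2 equiv)
Product: 8, 1,3‑bis‑O‑[(E)‑3‑(2,2‑dimethyl‑1,3‑benzodioxol‑5‑yl)prop‑2‑enoyl]‑4,5‑O‑[(2S,3S)‑2,3‑dimethoxybutane‑2,3‑diyl]quinic acid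
Conditions: 2‑mesityl‑6,7‑dihydro‑5H‑pyrrolo[2,1‑c][1,2,4]triazol‑2‑ium BF4 (achiral, 20 mol %), 3,3′,5,5′‑tetra‑tert‑butyl‑4,4′‑diphenoquinone (10 mol %), Mg(OTf)2 (20 mol %), DBU (2.5 equiv), nBu4NBF4 (0.1 M), MeCN, 4 Å MS, 40 °C, dark. Cell: large RVC anode, Pt‑wire cathode (quasi‑divided), constant current, 2.3 F per mol of 7, with 7 added by syringe pump at the rate of charge passage. Work‑up: 10 % citric acid.
Reagents that add atoms: none (both new acyl units come from reactant 7)
Why: Proposed new method: the NHC adds to 7 to give a Breslow intermediate (oxidised near −0.9 V vs SCE), which the diphenoquinone converts in solution into the (E)‑α,β‑unsaturated acyl azolium faster than homoenolate protonation; the resulting bisphenol is re‑oxidised at the anode, more than 1 V below the onset for the aryl‑alkene or for Kolbe/Hofer–Moest loss of the carboxylate, while H2 forms at the cathode and regenerates DBU; O‑3 is acylated by normal base‑assisted 1,2‑addition, whereas the tertiary O‑1 is acylated because its geminal, Mg‑chelated carboxylate either acts as an intramolecular general base or captures the acyl azolium as a mixed anhydride that collapses by a five‑membered 1,4‑O→O acyl shift through a 2‑hydroxy‑1,3‑dioxolan‑4‑one; only O–H and acyl C–O bonds change, so all stereocentres and the E‑geometry are retained; the closest known reaction types are NHC‑catalysed anodic (or stoichiometric quinone) oxidative esterification of aldehydes with simple primary and secondary alcohols, and acyl‑azolium acylation of activated tertiary α‑hydroxy carbonyl compounds, neither of which has been shown for a tertiary α‑hydroxy acid, a syn‑diaxial diol or an anodically recycled quinone.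

**Step 5**
Reactants: 8
Product: 9, 1,3‑di‑O‑caffeoylquinic acid, (1R,3R,4S,5R)
Conditions: TFA/H2O 9:1, 0 °C → rt, 2 h, dark; dilute with H2O, lyophilise; C18 (H2O/MeCN, 0.1 % HCO2H)
Reagents that add atoms: none (water, O, gives only H to 9; its oxygen leaves in acetone and butanedione)
Why: All three masking groups are ketals and are cleaved together by acid‑catalysed ketal hydrolysis via oxocarbenium ions, which leaves the esters, E‑alkenes and carbinol C–O bonds intact, and the acidic medium suppresses base‑promoted O3→O4 acyl migration.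

## Compound list
1 | (−)‑quinic acid | O[C@@H]1C[C@@](O)(C(=O)O)C[C@@H](O)[C@@H]1O | starting material
2 | butane‑2,3‑dione | CC(=O)C(C)=O | starting material
3 | methyl 4,5‑O‑[(2S,3S)‑2,3‑dimethoxybutane‑2,3‑diyl]quinate | O[C@@H]1C[C@@](O)(C(=O)OC)C[C@H]2O[C@](C)(OC)[C@@](C)(OC)O[C@H]12 | intermediate
4 | 4,5‑O‑[(2S,3S)‑2,3‑dimethoxybutane‑2,3‑diyl]quinic acid | O[C@@H]1C[C@@](O)(C(=O)O)C[C@H]2O[C@](C)(OC)[C@@](C)(OC)O[C@H]12 | intermediate
5 | 5‑bromo‑2,2‑dimethyl‑1,3‑benzodioxole | Brc1ccc2OC(C)(C)Oc2c1 | starting material
6 | acrolein diethyl acetal | C=CC(OCC)OCC | starting material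
7 | (E)‑3‑(2,2‑dimethyl‑1,3‑benzodioxol‑5‑yl)prop‑2‑enal | O=C/C=C/c1ccc2OC(C)(C)Oc2c1 | intermediate
8 | 1,3‑bis‑O‑(acetonide‑caffeoyl)‑4,5‑O‑BDA‑quinic acid | O=C(/C=C/c1ccc2OC(C)(C)Oc2c1)O[C@@H]3C[C@@](OC(=O)/C=C/c4ccc5OC(C)(C)Oc5c4)(C(=O)O)C[C@H]6O[C@](C)(OC)[C@@](C)(OC)O[C@H]36 | intermediate
9 | 1,3‑dicaffeoylquinic acid | O=C(/C=C/c1ccc(O)c(O)c1)O[C@@H]1C[C@@](OC(=O)/C=C/c2ccc(O)c(O)c2)(C(=O)O)C[C@@H](O)[C@@H]1O | target

## Step count and risks
Total steps: 5. Longest linear sequence: 4 (1 → 3 → 4 → 8 → 9).

Steps most likely to fail:
1. **Step 4 (proposed new step).**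
   - Risks: the reaction may stop at the O‑3 monoester because the tertiary O‑1 is too slow. Saturated ester may form by homoenolate protonation. The acyl azolium may be lost at the cathode.
   - Fallback (known chemistry): abandon oxidative acyl‑azolium transfer. Run a Heck reaction of 5 with acrylic acid to get the protected caffeic acid, convert it with (COCl)2 to the acid chloride, and acylate 4 with DMAP/pyridine in CH2Cl2 at 40 °C to reach the same 8.
   - If O‑1 still resists: open Meldrum's acid with the 1‑ and 3‑OH groups (toluene, reflux) to the bis(malonic half‑ester), then carry out a Knoevenagel–Doebner condensation with 3,4‑dihydroxybenzaldehyde.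
2. **Step 5.**
   - Risks: the catechol acetonides cleave more slowly than the BDA group. Long acid exposure risks 1,5‑lactonisation or O3→O4 migration.
   - Fallback: switch to orthogonal masking. Use the bis‑O‑allyl enal in step 4, remove the allyl groups under neutral Pd(PPh3)4/N‑methylaniline conditions, then cleave only the BDA group with about 10 min of TFA/H2O.
3. **Step 3.**
   - Risks: β‑H elimination toward the acetal gives the 3‑arylpropanoate ester instead, and the electron‑rich bromide may react sluggishly.
   - Fallback: build the enal by carbonyl olefination. Br/Li exchange on 5 (nBuLi, −78 °C) and a DMF quench give the aldehyde, followed by Wittig reaction with Ph3P=CHCHO (toluene, 90 °C).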